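**Plan**
- Retrosynthesis: the 7-OH is unmasked last from a benzyl ether, and the chromone C2–H is traced back to the lactone carbonyl of a 3-aryl-4-hydroxycoumarin, one oxidation level higher at C2.
- Ring C is then cut at O1–C2 and C4–C4a. Its C2–C3–C4 unit, with oxygen on C2 and C4 either side of the aryl-bearing C3, is a hidden arylmalonate; C4 sits on C4a and C2 on O1 of a ring A phenol.
- The arylmalonate is cut at its aryl–C bond (bromotrimethoxybenzene plus diethyl malonate); the phenol comes from isovanillin by benzylation and Baeyer–Villiger oxidation.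
- Forward: ring A and the trimethoxyphenyl ring are bought; ring C is the only ring made, in the thermal phenol–malonate annulation, followed by O-silylation, hydride reduction with acid treatment, and hydrogenolysis.
- Stereochemistry: the target has no stereocentre; the sp3 centres that appear transiently in the reduction step are erased by dehydration.

Key step: step 4

Remark on the chemistry: ring positions follow chromone numbering (O1, C2, C3, C4, C4a, C5–C8, C8a). In the phenol, C1 carries the hydroxyl, C3 the benzyloxy and C4 the methoxy group.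

**Step 1**
Reactants: 1 isovanillin (3-hydroxy-4-methoxybenzaldehyde)
Product: 2 3-(benzyloxy)-4-methoxybenzaldehyde
Conditions: BnBr, K2CO3, DMF, 60 °C
Reagents that add atoms: benzyl bromide, BrCc1ccccc1
Why: Williamson ether synthesis, in which the phenoxide formed with K2CO3 displaces bromide from the benzylic halide by SN2 and the aldehyde is untouched.

**Step 2**
Reactants: 2 3-(benzyloxy)-4-methoxybenzaldehyde
Product: 4 3-(benzyloxy)-4-methoxyphenol, via aryl formate 3 (not isolated)
Conditions: mCPBA, CH2Cl2, 0 °C to rt; aq. NaHCO3 wash; then K2CO3 (cat.), MeOH, rt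
Reagents that add atoms: mCPBA (3-chloroperoxybenzoic acid), OOC(=O)c1cccc(Cl)c1
Why: Baeyer–Villiger oxidation of an electron-rich benzaldehyde, in which the para-methoxy-substituted aryl group migrates in preference to hydride to give the aryl formate, which is cleaved by base-catalysed methanolysis.

**Step 3**
Reactants: 5 5-bromo-1,2,3-trimethoxybenzene; 6 diethyl malonate
Product: 7 diethyl 2-(3,4,5-trimethoxyphenyl)malonate
Conditions: Pd(OAc)2 (cat.), P(t-Bu)3·HBF4 (cat.), K3PO4, toluene, 90 °C
Reagents that add atoms: none
Why: Palladium-catalysed α-arylation of a malonate enolate (oxidative addition of the aryl bromide to zerovalent palladium carrying the bulky, electron-rich phosphine, enolate exchange, C–C reductive elimination), where the more hindered and more acidic mono-aryl product resists a second arylation.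

**Step 4**
Reactants: 4 3-(benzyloxy)-4-methoxyphenol; 7 diethyl 2-(3,4,5-trimethoxyphenyl)malonate
Product: 11 7-(benzyloxy)-4-hydroxy-6-methoxy-3-(3,4,5-trimethoxyphenyl)-2H-chromen-2-one, via acylketene 8 (not isolated), via mixed malonate 9 (not isolated), via aryl ester ketene 10 (not isolated)
Conditions: Ph2O, 250 °C, N2 sweep with ethanol distilled out, about 3 h; cool, dilute with hexane, collect the solid
Reagents that add atoms: none
Why: At about 250 °C malonate 7 should lose ethanol to acylketene 8, which the phenol oxygen of 4 traps as mixed malonate 9 (O1–C2 bond); a second loss of ethanol gives ketene 10, whose ketene carbon is attacked by the ring carbon ortho to the ester oxygen (C4–C4a bond), and rearomatisation leaves the 4-hydroxycoumarin enol. The closest known reaction type is the thermal cyclocondensation of phenols with 2-substituted diethyl malonates to 3-substituted 4-hydroxycoumarins. Ring C, the only ring formed, closes by an intramolecular Friedel–Crafts-type C-acylation, a 6-exo-dig attack of the arene on the ketene carbon, after the intermolecular O-acylation. No stereocentre is created. The selectivity required is C-acylation at C6 of the phenol and not at C2: C6 is para to the benzyloxy donor and unhindered, whereas C2 lies between two oxygen substituents. Continuous removal of ethanol drives both acyl transfers, and the benzyl and methyl ethers are expected to tolerate the short heating period.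

**Step 5**
Reactants: 11 7-(benzyloxy)-4-hydroxy-6-methoxy-3-(3,4,5-trimethoxyphenyl)-2H-chromen-2-one
Product: 12 7-(benzyloxy)-6-methoxy-3-(3,4,5-trimethoxyphenyl)-4-[(triisopropylsilyl)oxy]-2H-chromen-2-one
Conditions: TIPSCl, Et3N, DMAP (cat.), CH2Cl2, 0 °C to rt
Reagents that add atoms: triisopropylsilyl chloride, CC(C)[Si](Cl)(C(C)C)C(C)C
Why: O-silylation of a vinylogous carboxylic acid (silyl enol ether formation), in which the acidic 4-hydroxyl is silylated as its ammonium salt, facile silyl shifts between the two oxygens should settle on the more stable 4-silyloxy-2-pyranone, and the bulky silyl group slows hydrolysis.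

**Step 6**
Reactants: 12 7-(benzyloxy)-6-methoxy-3-(3,4,5-trimethoxyphenyl)-4-[(triisopropylsilyl)oxy]-2H-chromen-2-one
Product: 15 7-(benzyloxy)-6-methoxy-3-(3,4,5-trimethoxyphenyl)-4H-chromen-4-one, via lactol 13 (not isolated), via 2-hydroxychromanone 14 (not isolated)
Conditions: i-Bu2AlH (1.1 equiv), CH2Cl2, −78 °C; then 2 M aq. HCl, THF, 0 °C to rt
Reagents that add atoms: none
Why: Proposed new method: the lactone C2=O is the only carbonyl of 12 and, as the terminus of a vinylogous carbonate whose C4 oxygen is capped, should accept a single hydride from i-Bu2AlH at −78 °C to give an aluminium hemiacetal that is stable in the cold; aqueous acid should then free lactol 13, hydrolyse the silyl enol ether to the 2-hydroxychroman-4-one 14 and eliminate water across C2–C3 to the conjugated 4-pyranone; the closest known reaction types are the i-Bu2AlH half-reduction of lactones (coumarins included) to lactols and the reduction–hydrolysis carbonyl transposition of vinylogous esters (Stork–Danheiser), while the closing dehydration of a 2-hydroxyisoflavanone is the final event of the classical deoxybenzoin route to isoflavones.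

**Step 7**
Reactants: 15 7-(benzyloxy)-6-methoxy-3-(3,4,5-trimethoxyphenyl)-4H-chromen-4-one
Product: 16 7-hydroxy-6-methoxy-3-(3,4,5-trimethoxyphenyl)-4H-chromen-4-one
Conditions: H2 (1 atm), Pd/C (10% palladium on carbon), EtOAc–THF, rt, stopped after one equivalent of H2
Reagents that add atoms: none
Why: Catalytic hydrogenolysis of a benzyl aryl ether, which is expected to be much faster than reduction of the conjugated, trisubstituted C2=C3 bond of the isoflavone, so the methyl ethers and the pyranone remain intact.

**Compound list**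
1 | isovanillin (3-hydroxy-4-methoxybenzaldehyde) | COc1ccc(C=O)cc1O | starting material
2 | 3-(benzyloxy)-4-methoxybenzaldehyde | COc1ccc(C=O)cc1OCc1ccccc1 | intermediate
3 | 3-(benzyloxy)-4-methoxyphenyl formate | COc1ccc(OC=O)cc1OCc1ccccc1 | intermediate
4 | 3-(benzyloxy)-4-methoxyphenol | COc1ccc(O)cc1OCc1ccccc1 | intermediate
5 | 5-bromo-1,2,3-trimethoxybenzene | COc1cc(Br)cc(OC)c1OC | starting material
6 | diethyl malonate | CCOC(=O)CC(=O)OCC | starting material
7 | diethyl 2-(3,4,5-trimethoxyphenyl)malonate | CCOC(=O)C(C(=O)OCC)c1cc(OC)c(OC)c(OC)c1 | intermediate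
8 | ethyl 3-oxo-2-(3,4,5-trimethoxyphenyl)prop-2-enoate (acylketene) | CCOC(=O)C(=C=O)c1cc(OC)c(OC)c(OC)c1 | intermediate
9 | 3-(benzyloxy)-4-methoxyphenyl ethyl 2-(3,4,5-trimethoxyphenyl)malonate (racemic) | CCOC(=O)C(C(=O)Oc1ccc(OC)c(OCc2ccccc2)c1)c1cc(OC)c(OC)c(OC)c1 | intermediate
10 | 3-(benzyloxy)-4-methoxyphenyl 3-oxo-2-(3,4,5-trimethoxyphenyl)prop-2-enoate (ketene) | O=C=C(C(=O)Oc1ccc(OC)c(OCc2ccccc2)c1)c1cc(OC)c(OC)c(OC)c1 | intermediate
11 | 7-(benzyloxy)-4-hydroxy-6-methoxy-3-(3,4,5-trimethoxyphenyl)-2H-chromen-2-one | COc1cc2c(O)c(-c3cc(OC)c(OC)c(OC)c3)c(=O)oc2cc1OCc1ccccc1 | intermediate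
12 | 7-(benzyloxy)-6-methoxy-3-(3,4,5-trimethoxyphenyl)-4-[(triisopropylsilyl)oxy]-2H-chromen-2-one | COc1cc2c(O[Si](C(C)C)(C(C)C)C(C)C)c(-c3cc(OC)c(OC)c(OC)c3)c(=O)oc2cc1OCc1ccccc1 | intermediate
13 | 7-(benzyloxy)-6-methoxy-3-(3,4,5-trimethoxyphenyl)-4-[(triisopropylsilyl)oxy]-2H-chromen-2-ol (racemic) | COc1cc2C(O[Si](C(C)C)(C(C)C)C(C)C)=C(c3cc(OC)c(OC)c(OC)c3)C(O)Oc2cc1OCc1ccccc1 | intermediate
14 | 7-(benzyloxy)-2-hydroxy-6-methoxy-3-(3,4,5-trimethoxyphenyl)chroman-4-one (mixture of stereoisomers) | COc1cc2C(=O)C(c3cc(OC)c(OC)c(OC)c3)C(O)Oc2cc1OCc1ccccc1 | intermediate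
15 | 7-(benzyloxy)-6-methoxy-3-(3,4,5-trimethoxyphenyl)-4H-chromen-4-one | COc1cc2c(=O)c(-c3cc(OC)c(OC)c(OC)c3)coc2cc1OCc1ccccc1 | intermediate
16 | 7-hydroxy-6-methoxy-3-(3,4,5-trimethoxyphenyl)-4H-chromen-4-one | COc1cc2c(=O)c(-c3cc(OC)c(OC)c(OC)c3)coc2cc1O | target

**Totals**
Total step count: 7.
Longest linear sequence: 6 steps (1 → 2 → 4 → 11 → 12 → 15 → 16; steps 1, 2, 4, 5, 6, 7). The malonate branch (step 3) joins at step 4.

**Steps most likely to fail**

Step 6 (lactone-to-chromone reduction). The aluminium hemiacetal may collapse to the ring-opened aldehyde and take up a second hydride (over-reduction). Hydride may instead add in conjugate fashion at C4, or the silyl group may be lost before the reduction is complete. The fallback uses only known chemistry, sets out from 11 and returns at 15. Heating 11 with aqueous NaOH in ethanol should open the lactone to the β-keto acid 3-[4-(benzyloxy)-2-hydroxy-5-methoxyphenyl]-3-oxo-2-(3,4,5-trimethoxyphenyl)propanoic acid F1. On acidification and warming this should lose carbon dioxide to the deoxybenzoin 1-[4-(benzyloxy)-2-hydroxy-5-methoxyphenyl]-2-(3,4,5-trimethoxyphenyl)ethan-1-one F2. Heating F2 with N,N-dimethylformamide dimethyl acetal in toluene should give the enaminone 1-[4-(benzyloxy)-2-hydroxy-5-methoxyphenyl]-3-(dimethylamino)-2-(3,4,5-trimethoxyphenyl)prop-2-en-1-one F3 (alkene geometry not controlled). Brief acid treatment should close F3 to 15 by conjugate addition of the phenol and loss of dimethylamine. C2 is thus excised and put back as a one-carbon unit, the classical deoxybenzoin route to isoflavones.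

Step 4 (thermal annulation). At 250 °C the benzyl ether may cleave or migrate, the malonate may lose an ethoxycarbonyl group to give the arylacetate, or ring acylation may occur between the two oxygens. The fallback sets out from 7 (with 4) and returns at 11; it replaces thermal ketene generation with an active-ester acylation at much lower temperature. Saponification of 7 with KOH in aqueous ethanol at rt and cold acidification should give 2-(3,4,5-trimethoxyphenyl)malonic acid F4. Esterification with 2,4,6-trichlorophenol and POCl3 should give bis(2,4,6-trichlorophenyl) 2-(3,4,5-trimethoxyphenyl)malonate F5. This active ester should condense with phenol 4 in refluxing bromobenzene, releasing trichlorophenol in both the O-acylation and the ring C-acylation, to give 11.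

Step 5 (O-silylation). Silylation may settle on the lactone carbonyl oxygen, giving the isomeric 2-silyloxychromone, or the vinylogous silyl ester may hydrolyse during isolation. The fallback sets out from 11 and returns at 15; it replaces the labile silyl enol ether with a stable alkyl enol ether that is unmasked by acid-promoted loss of methanol. It still relies on the hydride reduction proposed in step 6. Methylation of 11 with Me2SO4 and K2CO3 in refluxing acetone should give 7-(benzyloxy)-4,6-dimethoxy-3-(3,4,5-trimethoxyphenyl)-2H-chromen-2-one F6, which can be chromatographed free of any 2-methoxychromone isomer. Reduction with i-Bu2AlH at −78 °C should give the lactol 7-(benzyloxy)-4,6-dimethoxy-3-(3,4,5-trimethoxyphenyl)-2H-chromen-2-ol F7 (racemic). Aqueous HCl in THF should then expel methanol and water, through the hydroxychromanone 14, to give 15.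

**Further compounds**
F1 | step 6 | 3-[4-(benzyloxy)-2-hydroxy-5-methoxyphenyl]-3-oxo-2-(3,4,5-trimethoxyphenyl)propanoic acid (racemic) | COc1cc(C(=O)C(C(=O)O)c2cc(OC)c(OC)c(OC)c2)c(O)cc1OCc1ccccc1
F2 | step 6 | 1-[4-(benzyloxy)-2-hydroxy-5-methoxyphenyl]-2-(3,4,5-trimethoxyphenyl)ethan-1-one | COc1cc(C(=O)Cc2cc(OC)c(OC)c(OC)c2)c(O)cc1OCc1ccccc1
F3 | step 6 | 1-[4-(benzyloxy)-2-hydroxy-5-methoxyphenyl]-3-(dimethylamino)-2-(3,4,5-trimethoxyphenyl)prop-2-en-1-one (alkene geometry not defined) | COc1cc(C(=O)C(=CN(C)C)c2cc(OC)c(OC)c(OC)c2)c(O)cc1OCc1ccccc1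
F4 | step 4 | 2-(3,4,5-trimethoxyphenyl)malonic acid | COc1cc(C(C(=O)O)C(=O)O)cc(OC)c1OC
F5 | step 4 | bis(2,4,6-trichlorophenyl) 2-(3,4,5-trimethoxyphenyl)malonate | COc1cc(C(C(=O)Oc2c(Cl)cc(Cl)cc2Cl)C(=O)Oc2c(Cl)cc(Cl)cc2Cl)cc(OC)c1OC
F6 | step 5 | 7-(benzyloxy)-4,6-dimethoxy-3-(3,4,5-trimethoxyphenyl)-2H-chromen-2-one | COc1cc2c(OC)c(-c3cc(OC)c(OC)c(OC)c3)c(=O)oc2cc1OCc1ccccc1
F7 | step 5 | 7-(benzyloxy)-4,6-dimethoxy-3-(3,4,5-trimethoxyphenyl)-2H-chromen-2-ol (racemic) | COc1cc2C(OC)=C(c3cc(OC)c(OC)c(OC)c3)C(O)Oc2cc1OCc1ccccc1
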